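The plan cuts C5′–C6′, in the middle of the unfunctionalised (CH2)11 tether that links C2 of the 2,3-dihydropyran-4-one ring to the C12′=C13′ (Z)-olefin. Both atoms are unpolarised methylenes, so they are united as two like-polarity primary radicals. A nickel-electrocatalytic doubly decarboxylative cross-coupling expels two CO2 and forges the CH2–CH2 bond in one operation. It spares the olefin geometry, the ring's vinylogous ester and the base-sensitive C2 stereocentre. Its precursors are two free acids, each one carbon longer than its half: (Z)-heptadec-8-enoic acid (Wittig) and (R)-6-(6-methyl-4-oxo-2,3-dihydropyran-2-yl)hexanoic acid (BINOL–Ti aldol/cyclodehydration). Both are activated in the flask as N-hydroxyphthalimide esters.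

Key step: step 6

Locants: ring O1, C2 (stereocentre), C3, C4 (C=O), C5, C6 (C–CH3); side chain C1′–C21′ counted from C2.
Assumption: methyl 7-oxoheptanoate is taken as a catalogue compound, and the (S)-BINOL–Ti(IV) catalyst is taken to direct attack to the Si face of an unbranched aliphatic aldehyde, as in related BINOL–Ti carbonyl additions; should the correlation prove opposite, (R)-BINOL would be used.

Step 1
Reactants: 1 8-bromooctanoic acid
Product: 2 (7-carboxyheptyl)triphenylphosphonium bromide
Conditions: PPh3 (1.05 equiv), MeCN, reflux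
Reagents that add atoms: triphenylphosphine, c1ccc(cc1)P(c1ccccc1)c1ccccc1
Why: SN2 quaternisation of PPh3 by an unhindered primary bromide (phosphonium salt formation) should proceed cleanly, since the free carboxylic acid is a spectator.

Step 2
Reactants: 2 (7-carboxyheptyl)triphenylphosphonium bromide; 3 nonanal
Product: 5 (Z)-heptadec-8-enoic acid, via ylide carboxylate 4 (not isolated)
Conditions: NaHMDS (2.1 equiv), THF, 0 °C; then 3, −78 °C → rt; dilute HCl work-up
Reagents that add atoms: none
Why: Wittig olefination, in which the non-stabilised, lithium-free ylide should add to nonanal under kinetic control through the cis-oxaphosphetane and so set the later C12′=C13′ olefin as Z, any E isomer being removable on AgNO3-impregnated silica.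

Step 3
Reactants: 6 acetylacetone
Product: 7 (3Z)-2,4-bis(trimethylsilyloxy)penta-1,3-diene
Conditions: TMSOTf (2.2 equiv), Et3N (2.5 equiv), Et2O, 0 °C → rt; distillation
Reagents that add atoms: trimethylsilyl trifluoromethanesulfonate, C[Si](C)(C)OS(=O)(=O)C(F)(F)F
Why: Double soft enolisation/O-silylation of a 1,3-diketone with a silyl triflate and a tertiary amine is the standard access to 1,3-bis(silyloxy)-1,3-dienes (masked acetylacetone dianion), and the C3=C4 geometry is of no consequence because step 4 erases it.

Step 4
Reactants: 7 (3Z)-2,4-bis(trimethylsilyloxy)penta-1,3-diene; 8 methyl 7-oxoheptanoate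
Product: 11 methyl 6-[(2R)-6-methyl-4-oxo-3,4-dihydro-2H-pyran-2-yl]hexanoate, via silyl aldol adduct 9 (not isolated), via hydroxy diketone 10 (not isolated)
Conditions: (S)-BINOL (10 mol %), Ti(OiPr)4 (10 mol %), 4 Å MS, THF, −78 → −20 °C; then TFA, CH2Cl2, 0 °C → rt
Reagents that add atoms: none
Why: Catalytic asymmetric vinylogous Mukaiyama aldol reaction (a formal hetero-Diels–Alder reaction), in which the (S)-BINOL–Ti(IV) Lewis acid should expose the Si face of the aldehyde to the terminal CH2 of 7 and set C2 as R, after which TFA strips both silyl groups and 10 closes by hemiketalisation at the distal carbonyl and dehydration without touching the C–O bond of the stereocentre.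

Step 5
Reactants: 11 methyl 6-[(2R)-6-methyl-4-oxo-3,4-dihydro-2H-pyran-2-yl]hexanoate
Product: 12 6-[(2R)-6-methyl-4-oxo-3,4-dihydro-2H-pyran-2-yl]hexanoic acid
Conditions: immobilised Candida antarctica lipase B, pH 7 phosphate buffer/acetone, 30 °C
Reagents that add atoms: water, O
Why: Lipase-catalysed ester hydrolysis should cleave an unhindered methyl ester at the end of a fatty chain at pH 7, where neither hydroxide addition to the vinylogous ester nor E1cB ring opening (the racemisation path of C2) should compete.

Step 6
Reactants: 5 (Z)-heptadec-8-enoic acid (3 equiv); 12 6-[(2R)-6-methyl-4-oxo-3,4-dihydro-2H-pyran-2-yl]hexanoic acid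
Product: 15 (2R)-2-[(12Z)-henicos-12-en-1-yl]-6-methyl-2,3-dihydro-4H-pyran-4-one, via alkenyl NHPI ester 13 (not isolated), via pyranone NHPI ester 14 (not isolated)
Conditions: N-hydroxyphthalimide and DIC (1 equiv each per CO2H), cat. DMAP, CH2Cl2, rt; solvent switch to DMF; NiCl2·6H2O (20 mol %), 4,4′,4″-tri-tert-butylterpyridine (20 mol %), NaI, Zn(+)/RVC(−), undivided cell, constant current, rt; dilute HCl work-up
Reagents that add atoms: none
Why: DIC esterifies both acids with N-hydroxyphthalimide, and cathodically generated low-valent (terpyridine)nickel then transfers one electron to each N-acyloxyphthalimide, which fragments to phthalimide anion, CO2 and a primary radical (C6′ from 13, C5′ from 14). Successive capture of the two radicals at nickel gives a dialkylnickel(III) species whose reductive elimination forges C5′–C6′, the zinc anode supplying the two electrons. The closest known reaction type is this very nickel-electrocatalytic doubly decarboxylative C(sp3)–C(sp3) cross-coupling of redox-active esters, established for primary/primary pairs and best seen as a reductive, catalysed counterpart of mixed Kolbe electrolysis. No ring is closed and no stereocentre is made; C2 lies five methylenes from the radical site, and the neutral aprotic medium should give the retro-oxa-Michael racemisation pathway no opening. The selectivity needed is hetero- over homocoupling, which is only statistical for two primary radicals and is therefore secured by the threefold excess of the cheaper 5, the two homodimers (an apolar C32 diene and a polar bis-pyranone) differing sharply in polarity from 15. Chemoselectivity rests on the substrate: the imide esters are reduced far more easily than the vinylogous ester, the electron-rich C5=C6 bond of the ring is a poor acceptor for nucleophilic alkyl radicals, and the C12′=C13′ olefin is too remote (only 7-exo/8-endo modes) to trap the C6′ radical, so its Z geometry should persist.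

Compound list
1 | 8-bromooctanoic acid | OC(=O)CCCCCCCBr | starting material
2 | (7-carboxyheptyl)triphenylphosphonium bromide | OC(=O)CCCCCCC[P+](c1ccccc1)(c1ccccc1)c1ccccc1.[Br-] | intermediate
3 | nonanal | CCCCCCCCC=O | starting material
4 | sodium 8-(triphenyl-λ5-phosphanylidene)octanoate (ylide carboxylate, not isolated) | [Na+].[O-]C(=O)CCCCCCC=P(c1ccccc1)(c1ccccc1)c1ccccc1 | intermediate
5 | (Z)-heptadec-8-enoic acid | CCCCCCCC/C=C\CCCCCCC(=O)O | intermediate
6 | acetylacetone (pentane-2,4-dione) | CC(=O)CC(C)=O | starting material
7 | (3Z)-2,4-bis(trimethylsilyloxy)penta-1,3-diene (drawn Z; geometry inconsequential) | C=C(O[Si](C)(C)C)/C=C(/C)O[Si](C)(C)C | intermediate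
8 | methyl 7-oxoheptanoate | COC(=O)CCCCCC=O | starting material
9 | methyl (7R,10Z)-9-oxo-7,11-bis(trimethylsilyloxy)dodec-10-enoate (not isolated) | COC(=O)CCCCC[C@@H](O[Si](C)(C)C)CC(=O)/C=C(/C)O[Si](C)(C)C | intermediate
10 | methyl (7R)-7-hydroxy-9,11-dioxododecanoate (not isolated) | COC(=O)CCCCC[C@@H](O)CC(=O)CC(C)=O | intermediate
11 | methyl 6-[(2R)-6-methyl-4-oxo-3,4-dihydro-2H-pyran-2-yl]hexanoate | COC(=O)CCCCC[C@@H]1CC(=O)C=C(C)O1 | intermediate
12 | 6-[(2R)-6-methyl-4-oxo-3,4-dihydro-2H-pyran-2-yl]hexanoic acid | OC(=O)CCCCC[C@@H]1CC(=O)C=C(C)O1 | intermediate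
13 | 1,3-dioxoisoindolin-2-yl (Z)-heptadec-8-enoate (not isolated) | CCCCCCCC/C=C\CCCCCCC(=O)ON1C(=O)c2ccccc2C1=O | intermediate
14 | 1,3-dioxoisoindolin-2-yl 6-[(2R)-6-methyl-4-oxo-3,4-dihydro-2H-pyran-2-yl]hexanoate (not isolated) | O=C(CCCCC[C@@H]1CC(=O)C=C(C)O1)ON1C(=O)c2ccccc2C1=O | intermediate
15 | (2R)-2-[(12Z)-henicos-12-en-1-yl]-6-methyl-2,3-dihydro-4H-pyran-4-one | CCCCCCCC/C=C\CCCCCCCCCCC[C@@H]1CC(=O)C=C(C)O1 | target

Total step count: 6
Longest linear sequence: 4 steps (steps 3, 4, 5, 6; 6 → 7 → 11 → 12 → 15)

Steps most likely to fail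

1. Step 6.
- **What may go wrong:** the coupling may be eroded by statistical homocoupling. Hydrogen-atom abstraction or β-hydride elimination may occur at nickel before the second radical arrives. Nickel hydride may cause Z→E drift of the olefin, and the vinylogous ester may be attacked at the cathode.
- **Fallback:** it sets out from acid 5 and comes back at target 15. The same C5′–C6′ bond would be made before the sensitive ring exists. This uses classical mixed Kolbe anodic coupling (Pt/Pt, MeOH, partial neutralisation with NaOMe, high current density) of 5 with a large excess of commercial monomethyl pimelate. It is the well-tried anodic chain extension of Z-alkenoic acids with half-esters and should give methyl (13Z)-docos-13-enoate F1. DIBAL-H (toluene, −78 °C) would give (13Z)-docos-13-enal F2. The aldol/cyclodehydration conditions of step 4 with diene 7 would then lead through (2Z,6R,18Z)-2,6-bis(trimethylsilyloxy)heptacosa-2,18-dien-4-one F3 and (6R,18Z)-6-hydroxyheptacos-18-ene-2,4-dione F4 to 15.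

2. Step 4.
- **What may go wrong:** facial discrimination may be insufficient for an unbranched aldehyde. A silyl-cation-catalysed background aldol may compete, or acid may induce β-elimination of the carbinol during ring closure.
- **Fallback:** it sets out from aldehyde 8 and comes back at ester 11. The carbinol centre would be set by a stoichiometric, reagent-controlled Brown allylation instead of a catalytic aldol.
  - (−)-B-Allyldiisopinocampheylborane, derived from (+)-α-pinene, adds to the Si face of unbranched aldehydes (Et2O, −78 °C, buffered perborate work-up). It should give methyl (7R)-7-hydroxydec-9-enoate F5.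
  - TBSCl/imidazole gives methyl (7R)-7-(tert-butyldimethylsilyloxy)dec-9-enoate F6.
  - Ozonolysis (O3, then Me2S) gives methyl (7R)-7-(tert-butyldimethylsilyloxy)-9-oxononanoate F7.
  - 1-Propynylmagnesium bromide (THF, −78 °C, aldehyde-selective) gives methyl (7R)-7-(tert-butyldimethylsilyloxy)-9-hydroxydodec-10-ynoate F8, whose C9 epimers are inconsequential.
  - Dess–Martin oxidation gives methyl (7R)-7-(tert-butyldimethylsilyloxy)-9-oxododec-10-ynoate F9.
  - HF·pyridine frees methyl (7R)-7-hydroxy-9-oxododec-10-ynoate F10, which a cationic gold(I) catalyst should close by 6-endo-dig oxa-cyclisation to 11.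

3. Step 5.
- **What may go wrong:** enzymatic turnover may be sluggish on a poorly water-soluble substrate. If chemical saponification were pressed into service, hydroxide could open the ring and racemise C2 by retro-oxa-Michael reaction.
- **Fallback:** it sets out from diene 7 and comes back at acid 12. The carboxyl group would be carried as an acid-labile tert-butyl ester, so that no hydrolysis is needed. Commercial 7-oxoheptanoic acid would be esterified with tert-butyl 2,2,2-trichloroacetimidate (CH2Cl2/cyclohexane, rt) to tert-butyl 7-oxoheptanoate F11. The aldol of step 4 with 7 would give tert-butyl (7R,10Z)-9-oxo-7,11-bis(trimethylsilyloxy)dodec-10-enoate F12. An excess of TFA would then carry it through tert-butyl (7R)-7-hydroxy-9,11-dioxododecanoate F13 and tert-butyl 6-[(2R)-6-methyl-4-oxo-3,4-dihydro-2H-pyran-2-yl]hexanoate F14 to 12 by alkyl–oxygen cleavage.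

Further compounds
F1 | step 6 | methyl (13Z)-docos-13-enoate | CCCCCCCC/C=C\CCCCCCCCCCCC(=O)OC
F2 | step 6 | (13Z)-docos-13-enal | CCCCCCCC/C=C\CCCCCCCCCCCC=O
F3 | step 6 | (2Z,6R,18Z)-2,6-bis(trimethylsilyloxy)heptacosa-2,18-dien-4-one | CCCCCCCC/C=C\CCCCCCCCCCC[C@@H](O[Si](C)(C)C)CC(=O)/C=C(/C)O[Si](C)(C)C
F4 | step 6 | (6R,18Z)-6-hydroxyheptacos-18-ene-2,4-dione | CCCCCCCC/C=C\CCCCCCCCCCC[C@@H](O)CC(=O)CC(C)=O
F5 | step 4 | methyl (7R)-7-hydroxydec-9-enoate | COC(=O)CCCCC[C@@H](O)CC=C
F6 | step 4 | methyl (7R)-7-(tert-butyldimethylsilyloxy)dec-9-enoate | COC(=O)CCCCC[C@@H](O[Si](C)(C)C(C)(C)C)CC=C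
F7 | step 4 | methyl (7R)-7-(tert-butyldimethylsilyloxy)-9-oxononanoate | COC(=O)CCCCC[C@@H](O[Si](C)(C)C(C)(C)C)CC=O
F8 | step 4 | methyl (7R)-7-(tert-butyldimethylsilyloxy)-9-hydroxydodec-10-ynoate (C9 epimers) | COC(=O)CCCCC[C@@H](O[Si](C)(C)C(C)(C)C)CC(O)C#CC
F9 | step 4 | methyl (7R)-7-(tert-butyldimethylsilyloxy)-9-oxododec-10-ynoate | COC(=O)CCCCC[C@@H](O[Si](C)(C)C(C)(C)C)CC(=O)C#CC
F10 | step 4 | methyl (7R)-7-hydroxy-9-oxododec-10-ynoate | COC(=O)CCCCC[C@@H](O)CC(=O)C#CC
F11 | step 5 | tert-butyl 7-oxoheptanoate | CC(C)(C)OC(=O)CCCCCC=O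
F12 | step 5 | tert-butyl (7R,10Z)-9-oxo-7,11-bis(trimethylsilyloxy)dodec-10-enoate | CC(C)(C)OC(=O)CCCCC[C@@H](O[Si](C)(C)C)CC(=O)/C=C(/C)O[Si](C)(C)C
F13 | step 5 | tert-butyl (7R)-7-hydroxy-9,11-dioxododecanoate | CC(C)(C)OC(=O)CCCCC[C@@H](O)CC(=O)CC(C)=O
F14 | step 5 | tert-butyl 6-[(2R)-6-methyl-4-oxo-3,4-dihydro-2H-pyran-2-yl]hexanoate | CC(C)(C)OC(=O)CCCCC[C@@H]1CC(=O)C=C(C)O1
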